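**Plan**

- Numbering used below: indene/indane C1 (aryl-bearing), C2, C3 (benzyl-bearing); dihydrobenzofuran O1, C2, C3, C3a, C4 (O), C5, C6, C7, C7a.
- Retrosynthesis: first cut the two aryl–C(sp3) bonds that tie benzofuran C6 to indane C2 and benzofuran C5 to the exocyclic benzylic carbon (a formal (3+2) annulation of an aryne with a 3-benzylindene). Then cut the indene C3–benzyl bond (ketone addition), the indanone C3–aryl bond (reductive Heck) and, in the other half, the dihydrofuran C2–C3 bond (carbene C–H insertion).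
- Forward: indanone 5 → indene 9; separately dihydrobenzofuran 19/20 → silyl triflate 26; then aryne ene reaction and Friedel–Crafts closure build the second cyclopentane of the dibenzobicyclo[3.3.0]octadiene core; two deprotections follow.
- Enabling feature: the C2=C3 double bond of 9 with the allylic CH2 on C3 is an ene donor. After C–C bond formation at C2 it becomes a 4-alkoxystyrene, i.e. a latent benzylic cation 1,3 to the new aryl group. The benzofuran ring, oxygenated at C4 and C7a, is an aryne polarised for attack at C6 and then a Friedel–Crafts nucleophile at C5.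
- Stereochemistry: indane C1 from an asymmetric reductive Heck reaction; dihydrofuran C3 from a catalyst-controlled Rh(II) carbene C–H insertion and C2 by acid equilibration to trans; the three other core centres arise in the key step under control of C1 (ene anti to the aryl group, forced cis ring fusion, exo aryl).

Key step: step 16

Assumption: Rh2(S-PTAD)4 is taken to give the (3S) centre in step 10 and the (S)-bisphosphine the (R) centre in step 3; if either sense of induction is the reverse, the antipodal catalyst is used and nothing else changes.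

**Route**

Step 1
Reactants: 1 1-[3,5-bis(benzyloxy)phenyl]ethan-1-one
Product: 2 1-[3,5-bis(benzyloxy)-2-bromophenyl]ethan-1-one
Conditions: NBS (1.05 equiv), MeCN, 0 °C to rt
Reagents that add atoms: N-bromosuccinimide, O=C1CCC(=O)N1Br
Why: Electrophilic aromatic bromination; the position next to the acetyl group is ortho to one and para to the other benzyloxy group and less hindered than C4 between the two ethers, as is usual for 3,5-dialkoxyaryl carbonyl compounds.

Step 2
Reactants: 2 1-[3,5-bis(benzyloxy)-2-bromophenyl]ethan-1-one; 3 4-(benzyloxy)benzaldehyde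
Product: 4 (E)-1-[3,5-bis(benzyloxy)-2-bromophenyl]-3-[4-(benzyloxy)phenyl]prop-2-en-1-one
Conditions: NaOH (aq), EtOH/THF, rt
Reagents that add atoms: none
Why: Claisen–Schmidt (crossed aldol) condensation of a methyl ketone with a non-enolisable aldehyde, which should give the E-enone after dehydration.

Step 3
Reactants: 4 (E)-1-[3,5-bis(benzyloxy)-2-bromophenyl]-3-[4-(benzyloxy)phenyl]prop-2-en-1-one
Product: 5 (3R)-4,6-bis(benzyloxy)-3-[4-(benzyloxy)phenyl]indan-1-one
Conditions: Pd(OAc)2 (5 mol%), (S)-Xyl-MeO-BIPHEP (6 mol%), HCO2Na (2 equiv), DMF, 80 °C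
Reagents that add atoms: none
Why: Asymmetric intramolecular reductive Heck reaction (oxidative addition into C–Br, 5-endo carbopalladation of the enone β-carbon, formate reduction of the Pd enolate); the chiral bisphosphine selects the enone face and so sets C3, which is β to the ketone and therefore configurationally stable.

Step 4
Reactants: 5 (3R)-4,6-bis(benzyloxy)-3-[4-(benzyloxy)phenyl]indan-1-one; 6 4-(benzyloxy)benzyl chloride
Product: 9 (1R)-5,7-bis(benzyloxy)-3-[4-(benzyloxy)benzyl]-1-[4-(benzyloxy)phenyl]-1H-indene, via benzylic Grignard reagent 7 (not isolated), via tertiary indanol 8 (not isolated)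
Conditions: 6, Mg, THF, 0 °C; CeCl3, −78 °C, then 5; aq NH4Cl; then p-TsOH·H2O (5 mol%), PhMe, 40 °C
Reagents that add atoms: none
Why: Grignard (organocerium) 1,2-addition to the ketone followed by acid-catalysed E1 dehydration, which should place the double bond in the ring (3-benzylindene) under equilibrating conditions; no base touches C1–H, so the centre set in step 3 is kept.

Step 5
Reactants: 10 2,4,6-trihydroxybenzaldehyde
Product: 11 4-(allyloxy)-2,6-dihydroxybenzaldehyde
Conditions: allyl bromide (1.0 equiv), K2CO3 (1.0 equiv), acetone, rt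
Reagents that add atoms: allyl bromide, C=CCBr
Why: Williamson etherification; the 4-hydroxyl is the most acidic and the only one not hydrogen-bonded to the formyl group, so one equivalent of allyl bromide should alkylate it selectively.

Step 6
Reactants: 11 4-(allyloxy)-2,6-dihydroxybenzaldehyde; 6 4-(benzyloxy)benzyl chloride
Product: 12 4-(allyloxy)-2,6-bis{[4-(benzyloxy)benzyl]oxy}benzaldehyde
Conditions: 6 (2.3 equiv), K2CO3, KI (cat.), DMF, 60 °C
Reagents that add atoms: none
Why: Williamson etherification of the two chelated ortho-hydroxyls under forcing conditions; the two identical 4-(benzyloxy)benzyl ethers make the later C–H insertion degenerate.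

Step 7
Reactants: 12 4-(allyloxy)-2,6-bis{[4-(benzyloxy)benzyl]oxy}benzaldehyde; 13 1,3-bis(benzyloxy)-5-bromobenzene
Product: 15 (4-(allyloxy)-2,6-bis{[4-(benzyloxy)benzyl]oxy}phenyl)[3,5-bis(benzyloxy)phenyl]methanol (racemic), via aryl Grignard reagent 14 (not isolated)
Conditions: 13, Mg, THF, rt; then 12, 0 °C; aq NH4Cl
Reagents that add atoms: none
Why: Grignard addition of an aryl nucleophile to the aldehyde, which gives the diarylmethanol (its new centre is removed in step 8).

Step 8
Reactants: 15 (4-(allyloxy)-2,6-bis{[4-(benzyloxy)benzyl]oxy}phenyl)[3,5-bis(benzyloxy)phenyl]methanol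
Product: 16 (4-(allyloxy)-2,6-bis{[4-(benzyloxy)benzyl]oxy}phenyl)[3,5-bis(benzyloxy)phenyl]methanone
Conditions: MnO2 (excess), CH2Cl2, rt
Reagents that add atoms: none
Why: MnO2 oxidation of a doubly benzylic secondary alcohol to the benzophenone, mild enough for the allyl and benzyl ethers.

Step 9
Reactants: 16 (4-(allyloxy)-2,6-bis{[4-(benzyloxy)benzyl]oxy}phenyl)[3,5-bis(benzyloxy)phenyl]methanone
Product: 17 hydrazone of ketone 16
Conditions: N2H4·H2O (10 equiv), AcOH (cat.), n-BuOH, 110 °C, N2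
Reagents that add atoms: hydrazine (as hydrate), NN
Why: Hydrazone formation by condensation of the diaryl ketone with excess hydrazine, run hot because the carbonyl is flanked by two ortho-alkoxy groups and under nitrogen to avoid diimide reduction of the allyl group.

Step 10
Reactants: 17 hydrazone of ketone 16
Product: 19 (2R,3S)-cis-6-(allyloxy)-2-[4-(benzyloxy)phenyl]-4-{[4-(benzyloxy)benzyl]oxy}-3-[3,5-bis(benzyloxy)phenyl]-2,3-dihydrobenzofuran, via diaryldiazomethane 18 (not isolated)
Conditions: MnO2, CH2Cl2, 0 °C; filter; Rh2(S-PTAD)4 (1 mol%), CH2Cl2, −20 °C to rt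
Reagents that add atoms: none
Why: Oxidation of the hydrazone to the diaryldiazomethane and Rh(II)-catalysed enantioselective intramolecular 1,5 C–H insertion of the donor/donor carbene into a benzylic ether C–H (either of the two equivalent ethers gives the same product); the chiral carboxylate catalyst sets C3, while C2 is expected mainly cis and is corrected in step 11.

Step 11
Reactants: 19 (2R,3S)-cis-6-(allyloxy)-2-[4-(benzyloxy)phenyl]-4-{[4-(benzyloxy)benzyl]oxy}-3-[3,5-bis(benzyloxy)phenyl]-2,3-dihydrobenzofuran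
Product: 20 (2S,3S)-trans-6-(allyloxy)-2-[4-(benzyloxy)phenyl]-3-[3,5-bis(benzyloxy)phenyl]-2,3-dihydrobenzofuran-4-ol
Conditions: TFA (10 vol%), pentamethylbenzene (3 equiv), CH2Cl2, 0 °C to rt
Reagents that add atoms: none
Why: Acidolysis of the remaining 4-alkoxybenzyl aryl ether with the cation trapped by pentamethylbenzene, together with reversible acid-induced heterolysis of the benzylic C2–O bond, which should equilibrate C2 to the more stable 2,3-trans isomer while C3 is untouched.

Step 12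
Reactants: 20 (2S,3S)-trans-6-(allyloxy)-2-[4-(benzyloxy)phenyl]-3-[3,5-bis(benzyloxy)phenyl]-2,3-dihydrobenzofuran-4-ol
Product: 21 (2S,3S)-6-(allyloxy)-2-[4-(benzyloxy)phenyl]-3-[3,5-bis(benzyloxy)phenyl]-2,3-dihydrobenzofuran-4-yl diethylcarbamate
Conditions: Et2NCOCl, K2CO3, MeCN, 70 °C
Reagents that add atoms: N,N-diethylcarbamoyl chloride, CCN(CC)C(Cl)=O
Why: O-carbamoylation of the phenol; the carbamate is stable to fluoride, to organolithium at −78 °C and to acid, and it weakens the donor strength of the C4 oxygen for the key step.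

Step 13
Reactants: 21 (2S,3S)-6-(allyloxy)-2-[4-(benzyloxy)phenyl]-3-[3,5-bis(benzyloxy)phenyl]-2,3-dihydrobenzofuran-4-yl diethylcarbamate
Product: 22 (2S,3S)-2-[4-(benzyloxy)phenyl]-3-[3,5-bis(benzyloxy)phenyl]-6-hydroxy-2,3-dihydrobenzofuran-4-yl diethylcarbamate
Conditions: Pd(PPh3)4 (5 mol%), morpholine, THF, rt
Reagents that add atoms: none
Why: Pd(0)-catalysed deallylation (Tsuji–Trost type, morpholine as allyl acceptor), orthogonal to the benzyl ethers and the carbamate.

Step 14
Reactants: 22 (2S,3S)-2-[4-(benzyloxy)phenyl]-3-[3,5-bis(benzyloxy)phenyl]-6-hydroxy-2,3-dihydrobenzofuran-4-yl diethylcarbamate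
Product: 23 (2S,3S)-2-[4-(benzyloxy)phenyl]-3-[3,5-bis(benzyloxy)phenyl]-5-bromo-6-hydroxy-2,3-dihydrobenzofuran-4-yl diethylcarbamate
Conditions: NBS (1.0 equiv), i-Pr2NH (10 mol%), CH2Cl2, −78 to −20 °C
Reagents that add atoms: N-bromosuccinimide, O=C1CCC(=O)N1Br
Why: ortho-Bromination of the free phenol by NBS with amine catalysis, expected at C5 (ortho to OH, para to the ring oxygen); a 7-bromo isomer would lead through the isomeric silyl triflate and aryne to the same ene adduct, so the site selectivity here is not critical.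

Step 15
Reactants: 23 (2S,3S)-2-[4-(benzyloxy)phenyl]-3-[3,5-bis(benzyloxy)phenyl]-5-bromo-6-hydroxy-2,3-dihydrobenzofuran-4-yl diethylcarbamate
Product: 26 (2S,3S)-2-[4-(benzyloxy)phenyl]-3-[3,5-bis(benzyloxy)phenyl]-4-[(diethylcarbamoyl)oxy]-5-(trimethylsilyl)-2,3-dihydrobenzofuran-6-yl trifluoromethanesulfonate, via aryl trimethylsilyl ether 24 (not isolated), via lithium ortho-silylphenoxide 25 (not isolated)
Conditions: HMDS, THF, 65 °C; evaporate; n-BuLi, THF, −78 °C; then Tf2O, −78 to 0 °C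
Reagents that add atoms: hexamethyldisilazane, C[Si](C)(C)N[Si](C)(C)C; trifluoromethanesulfonic anhydride, O=S(=O)(OS(=O)(=O)C(F)(F)F)C(F)(F)F
Why: O-silylation, bromine–lithium exchange with 1,3 O→C silyl migration (retro-Brook), then triflation of the phenoxide, the standard route to a 2-(trimethylsilyl)aryl triflate aryne precursor.

Step 16
Reactants: 9 (1R)-5,7-bis(benzyloxy)-3-[4-(benzyloxy)benzyl]-1-[4-(benzyloxy)phenyl]-1H-indene; 26 (2S,3S)-2-[4-(benzyloxy)phenyl]-3-[3,5-bis(benzyloxy)phenyl]-4-[(diethylcarbamoyl)oxy]-5-(trimethylsilyl)-2,3-dihydrobenzofuran-6-yl trifluoromethanesulfonate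
Product: 29 hepta-O-benzyl ether of the target carrying a diethylcarbamate on the benzofuran C4 oxygen (core centres all R; dihydrofuran 2S,3S), via aryne 27 (not isolated), via ene adduct 28 (not isolated)
Conditions: 9 (2 equiv), CsF (3 equiv), MeCN/PhMe (1:1), 25 °C; then evaporate, TFA (5 equiv), HFIP/CH2Cl2 (1:4), 0 °C, same flask
Reagents that add atoms: none
Why: CsF converts 26 into aryne 27, and C2 of the indene attacks its C6 terminus (the end remote from the C4 carbamate oxygen, the electrophilic end of a 3-oxygenated aryne) in a concerted aryne ene reaction that transfers a hydrogen of the benzylic CH2 to C5 and moves the double bond into the exocyclic position (28); acid then protonates this 4-alkoxystyrene at C3 and the resulting 4-(benzyloxy)benzyl cation attacks C5 of the benzofuran ring. The closest known reaction types are the intermolecular ene reaction of arynes with alkenes that carry allylic hydrogen and the Brønsted-acid hydroarylation of styrenes that gives 1-arylindanes (the closure used for pallidol-type cores). The one ring that closes, the second cyclopentane, does so by intramolecular Friedel–Crafts alkylation (cationic closure, endo with respect to the arene C5–C6 bond), which makes the overall event a formal (3+2) annulation of the aryne with the C2–C3–CH unit. Of the new centres, C2 is set in the ene step by approach of the aryne to the indene face opposite the C1 aryl group, the ring-fusion centre C3 can only become cis because a trans-fused diquinane cannot close (wrong-face protonation is reversible), and the aryl group on the cationic carbon takes the convex (exo) side in the cyclisation. The step needs three selectivities: ene regiochemistry (bond to C2 with hydrogen from the CH2 and not from C1–H) follows from bonding at the less substituted alkene carbon with charge building at the tertiary benzylic C3, aryne regiochemistry from the C4 oxygen, and ring closure at C5 and not C7 from the carbamate, which damps the C4 oxygen so that the ring oxygen directs para. The C1 centre of 9 is stable to acid and at risk only from base, hence the heterogeneous CsF, the excess of 9 and the absence of amine.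

Step 17
Reactants: 29 hepta-O-benzyl ether of the target carrying a diethylcarbamate on the benzofuran C4 oxygen
Product: 30 hepta-O-benzyl ether of the target (free hydroxyl on benzofuran C4)
Conditions: LiAlH4, THF, 0 to 65 °C; Rochelle salt work-up
Reagents that add atoms: none
Why: LiAlH4 reduction cleaves the aryl N,N-diethylcarbamate to the phenol (the carbamoyl carbon leaves as an N-methyl amine) and leaves the benzyl ethers and all stereocentres untouched.

Step 18
Reactants: 30 hepta-O-benzyl ether of the target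
Product: 31 CNP0198336.1
Conditions: H2 (1 atm), 10% Pd/C, EtOAc/MeOH, rt
Reagents that add atoms: none
Why: Catalytic hydrogenolysis of the seven benzyl ethers under neutral conditions, which should leave the diarylmethine centres and the dihydrobenzofuran intact and give the target.

**Compound list**

1 | 1-[3,5-bis(benzyloxy)phenyl]ethan-1-one | CC(=O)c1cc(OCc2ccccc2)cc(OCc2ccccc2)c1 | starting material
2 | 1-[3,5-bis(benzyloxy)-2-bromophenyl]ethan-1-one | CC(=O)c1cc(OCc2ccccc2)cc(OCc2ccccc2)c1Br | intermediate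
3 | 4-(benzyloxy)benzaldehyde | O=Cc1ccc(OCc2ccccc2)cc1 | starting material
4 | (E)-1-[3,5-bis(benzyloxy)-2-bromophenyl]-3-[4-(benzyloxy)phenyl]prop-2-en-1-one | O=C(/C=C/c1ccc(OCc2ccccc2)cc1)c1cc(OCc2ccccc2)cc(OCc2ccccc2)c1Br | intermediate
5 | (3R)-4,6-bis(benzyloxy)-3-[4-(benzyloxy)phenyl]indan-1-one | O=C1C[C@H](c2ccc(OCc3ccccc3)cc2)c2c(OCc3ccccc3)cc(OCc3ccccc3)cc12 | intermediate
6 | 4-(benzyloxy)benzyl chloride | ClCc1ccc(OCc2ccccc2)cc1 | starting material
7 | [4-(benzyloxy)benzyl]magnesium chloride | Cl[Mg]Cc1ccc(OCc2ccccc2)cc1 | intermediate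
8 | (3R)-4,6-bis(benzyloxy)-1-[4-(benzyloxy)benzyl]-3-[4-(benzyloxy)phenyl]indan-1-ol (both C1 epimers) | OC1(Cc2ccc(OCc3ccccc3)cc2)C[C@H](c2ccc(OCc3ccccc3)cc2)c2c(OCc3ccccc3)cc(OCc3ccccc3)cc12 | intermediate
9 | (1R)-5,7-bis(benzyloxy)-3-[4-(benzyloxy)benzyl]-1-[4-(benzyloxy)phenyl]-1H-indene | C1(Cc2ccc(OCc3ccccc3)cc2)=C[C@H](c2ccc(OCc3ccccc3)cc2)c2c(OCc3ccccc3)cc(OCc3ccccc3)cc12 | intermediate
10 | 2,4,6-trihydroxybenzaldehyde | O=Cc1c(O)cc(O)cc1O | starting material
11 | 4-(allyloxy)-2,6-dihydroxybenzaldehyde | O=Cc1c(O)cc(OCC=C)cc1O | intermediate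
12 | 4-(allyloxy)-2,6-bis{[4-(benzyloxy)benzyl]oxy}benzaldehyde | O=Cc1c(OCc2ccc(OCc3ccccc3)cc2)cc(OCC=C)cc1OCc1ccc(OCc2ccccc2)cc1 | intermediate
13 | 1,3-bis(benzyloxy)-5-bromobenzene | Brc1cc(OCc2ccccc2)cc(OCc2ccccc2)c1 | starting material
14 | [3,5-bis(benzyloxy)phenyl]magnesium bromide | Br[Mg]c1cc(OCc2ccccc2)cc(OCc2ccccc2)c1 | intermediate
15 | (4-(allyloxy)-2,6-bis{[4-(benzyloxy)benzyl]oxy}phenyl)[3,5-bis(benzyloxy)phenyl]methanol (racemic) | OC(c1cc(OCc2ccccc2)cc(OCc2ccccc2)c1)c1c(OCc2ccc(OCc3ccccc3)cc2)cc(OCC=C)cc1OCc1ccc(OCc2ccccc2)cc1 | intermediate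
16 | (4-(allyloxy)-2,6-bis{[4-(benzyloxy)benzyl]oxy}phenyl)[3,5-bis(benzyloxy)phenyl]methanone | O=C(c1cc(OCc2ccccc2)cc(OCc2ccccc2)c1)c1c(OCc2ccc(OCc3ccccc3)cc2)cc(OCC=C)cc1OCc1ccc(OCc2ccccc2)cc1 | intermediate
17 | hydrazone of ketone 16 | NN=C(c1cc(OCc2ccccc2)cc(OCc2ccccc2)c1)c1c(OCc2ccc(OCc3ccccc3)cc2)cc(OCC=C)cc1OCc1ccc(OCc2ccccc2)cc1 | intermediate
18 | diaryldiazomethane from 17 | [N-]=[N+]=C(c1cc(OCc2ccccc2)cc(OCc2ccccc2)c1)c1c(OCc2ccc(OCc3ccccc3)cc2)cc(OCC=C)cc1OCc1ccc(OCc2ccccc2)cc1 | intermediate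
19 | (2R,3S)-cis-6-(allyloxy)-2-[4-(benzyloxy)phenyl]-4-{[4-(benzyloxy)benzyl]oxy}-3-[3,5-bis(benzyloxy)phenyl]-2,3-dihydrobenzofuran | C=CCOc1cc2c(c(OCc3ccc(OCc4ccccc4)cc3)c1)[C@H](c1cc(OCc3ccccc3)cc(OCc3ccccc3)c1)[C@H](c1ccc(OCc3ccccc3)cc1)O2 | intermediate
20 | (2S,3S)-trans-6-(allyloxy)-2-[4-(benzyloxy)phenyl]-3-[3,5-bis(benzyloxy)phenyl]-2,3-dihydrobenzofuran-4-ol | C=CCOc1cc2c(c(O)c1)[C@H](c1cc(OCc3ccccc3)cc(OCc3ccccc3)c1)[C@@H](c1ccc(OCc3ccccc3)cc1)O2 | intermediate
21 | (2S,3S)-6-(allyloxy)-2-[4-(benzyloxy)phenyl]-3-[3,5-bis(benzyloxy)phenyl]-2,3-dihydrobenzofuran-4-yl diethylcarbamate | C=CCOc1cc2c(c(OC(=O)N(CC)CC)c1)[C@H](c1cc(OCc3ccccc3)cc(OCc3ccccc3)c1)[C@@H](c1ccc(OCc3ccccc3)cc1)O2 | intermediate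
22 | (2S,3S)-2-[4-(benzyloxy)phenyl]-3-[3,5-bis(benzyloxy)phenyl]-6-hydroxy-2,3-dihydrobenzofuran-4-yl diethylcarbamate | Oc1cc2c(c(OC(=O)N(CC)CC)c1)[C@H](c1cc(OCc3ccccc3)cc(OCc3ccccc3)c1)[C@@H](c1ccc(OCc3ccccc3)cc1)O2 | intermediate
23 | (2S,3S)-2-[4-(benzyloxy)phenyl]-3-[3,5-bis(benzyloxy)phenyl]-5-bromo-6-hydroxy-2,3-dihydrobenzofuran-4-yl diethylcarbamate | Oc1cc2c(c(OC(=O)N(CC)CC)c1Br)[C@H](c1cc(OCc3ccccc3)cc(OCc3ccccc3)c1)[C@@H](c1ccc(OCc3ccccc3)cc1)O2 | intermediate
24 | 6-O-trimethylsilyl ether of 23 | C[Si](C)(C)Oc1cc2c(c(OC(=O)N(CC)CC)c1Br)[C@H](c1cc(OCc3ccccc3)cc(OCc3ccccc3)c1)[C@@H](c1ccc(OCc3ccccc3)cc1)O2 | intermediate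
25 | lithium 6-phenoxide carrying the 5-trimethylsilyl group | [Li]Oc1cc2c(c(OC(=O)N(CC)CC)c1[Si](C)(C)C)[C@H](c1cc(OCc3ccccc3)cc(OCc3ccccc3)c1)[C@@H](c1ccc(OCc3ccccc3)cc1)O2 | intermediate
26 | (2S,3S)-2-[4-(benzyloxy)phenyl]-3-[3,5-bis(benzyloxy)phenyl]-4-[(diethylcarbamoyl)oxy]-5-(trimethylsilyl)-2,3-dihydrobenzofuran-6-yl trifluoromethanesulfonate | FC(F)(F)S(=O)(=O)Oc1cc2c(c(OC(=O)N(CC)CC)c1[Si](C)(C)C)[C@H](c1cc(OCc3ccccc3)cc(OCc3ccccc3)c1)[C@@H](c1ccc(OCc3ccccc3)cc1)O2 | intermediate
27 | 5,6-didehydro-2,3-dihydrobenzofuran (aryne) from 26 | CCN(CC)C(=O)OC1=C2[C@H](c3cc(OCc4ccccc4)cc(OCc4ccccc4)c3)[C@@H](c3ccc(OCc4ccccc4)cc3)OC2=CC#C1 | intermediate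
28 | ene adduct: (1R,2R)-5,7-bis(benzyloxy)-3-[4-(benzyloxy)benzylidene]-1-[4-(benzyloxy)phenyl]indane carrying at C2 (trans to the C1 aryl) the (2S,3S)-dihydrobenzofuran-6-yl group of 22 (alkene E/Z mixture) | c1ccccc1COc1ccc([C@@H]2c3c(OCc6ccccc6)cc(OCc6ccccc6)cc3C(=Cc3ccc(OCc6ccccc6)cc3)[C@H]2c2cc3c(c(OC(=O)N(CC)CC)c2)[C@H](c2cc(OCc6ccccc6)cc(OCc6ccccc6)c2)[C@@H](c2ccc(OCc6ccccc6)cc2)O3)cc1 | intermediate
29 | hepta-O-benzyl ether of the target with a diethylcarbamate on the benzofuran C4 oxygen | c1ccccc1COc1ccc([C@@H]2c3c(OCc6ccccc6)cc(OCc6ccccc6)cc3[C@H]3[C@H](c4ccc(OCc6ccccc6)cc4)c4c(cc5c(c4OC(=O)N(CC)CC)[C@H](c4cc(OCc6ccccc6)cc(OCc6ccccc6)c4)[C@@H](c4ccc(OCc6ccccc6)cc4)O5)[C@@H]23)cc1 | intermediate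
30 | hepta-O-benzyl ether of the target (free hydroxyl on benzofuran C4) | c1ccccc1COc1ccc([C@@H]2c3c(OCc6ccccc6)cc(OCc6ccccc6)cc3[C@H]3[C@H](c4ccc(OCc6ccccc6)cc4)c4c(cc5c(c4O)[C@H](c4cc(OCc6ccccc6)cc(OCc6ccccc6)c4)[C@@H](c4ccc(OCc6ccccc6)cc4)O5)[C@@H]23)cc1 | intermediate
31 | CNP0198336.1 | Oc1ccc([C@@H]2c3c(O)cc(O)cc3[C@H]3[C@H](c4ccc(O)cc4)c4c(cc5c(c4O)[C@H](c4cc(O)cc(O)c4)[C@@H](c4ccc(O)cc4)O5)[C@@H]23)cc1 | target

**Step count and risks**

Total step count: 18. Longest linear sequence: 14 steps (steps 5 to 18, from 10).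

Steps most likely to fail:

1. Step 16. Fluoride may act as a base on the doubly benzylic, cyclopentadiene-type C1–H of 9 faster than the ene reaction proceeds. That would cause racemisation, a 1,3-hydrogen shift, or addition of the indenyl anion to the aryne. The fallback forms the two bonds one after the other from the base-stable indanone. It sets out from 22 and 5 and comes back at 29. Phenol 22 is converted with Tf2O/pyridine into the aryl triflate F1. Pd-catalysed ketone α-arylation of 5 with F1 (Pd2(dba)3, XPhos, NaOtBu, toluene) should give the thermodynamically preferred trans-2,3-disubstituted indanone F2. Addition of 7 in the presence of CeCl3 gives the tertiary indanol F3. TFA in HFIP/CH2Cl2 dehydrates F3 to the same styrene as 28 and closes the ring, giving 29.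

2. Step 10. Carbene dimerisation (azine formation) or poor enantio-induction at the crowded di-ortho-substituted diaryl carbene may occur, made worse by incomplete hydrazone formation in step 9. The fallback builds the dihydrofuran by a polar annulation and resolves it. It sets out from 11 and comes back at 20. Excess 14 adds to 11 to give the 2,6-dihydroxybenzhydrol F4. Mild base converts F4 into an ortho-quinone methide, which undergoes (4+1) annulation with the ylide from [4-(benzyloxy)benzyl]dimethylsulfonium chloride F5 (made from 6 and dimethyl sulfide). This gives the racemic trans-dihydrobenzofuranol F6, which is resolved by preparative chromatography on a chiral stationary phase to give 20.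

3. Step 4. Elimination may go towards the exocyclic benzylidene isomer, which would give the wrong connectivity in the ene reaction. The fallback fixes the double bond position before the benzyl group is attached. It sets out from 5 and comes back at 9. Ketone 5 is converted with Tf2O and 2,6-di-tert-butyl-4-methylpyridine into the enol triflate F7. Negishi coupling of F7 with [4-(benzyloxy)benzyl]zinc chloride F8 (made from 6 and zinc dust) under Pd(PPh3)4 gives 9.

**Further compounds**

F1 | step 16 | (2S,3S)-2-[4-(benzyloxy)phenyl]-3-[3,5-bis(benzyloxy)phenyl]-4-[(diethylcarbamoyl)oxy]-2,3-dihydrobenzofuran-6-yl trifluoromethanesulfonate | FC(F)(F)S(=O)(=O)Oc1cc2c(c(OC(=O)N(CC)CC)c1)[C@H](c1cc(OCc3ccccc3)cc(OCc3ccccc3)c1)[C@@H](c1ccc(OCc3ccccc3)cc1)O2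
F2 | step 16 | (2R,3R)-trans-4,6-bis(benzyloxy)-3-[4-(benzyloxy)phenyl]indan-1-one carrying at C2 the dihydrobenzofuran-6-yl group of 22 | O=C1[C@@H](c2cc3c(c(OC(=O)N(CC)CC)c2)[C@H](c2cc(OCc4ccccc4)cc(OCc4ccccc4)c2)[C@@H](c2ccc(OCc4ccccc4)cc2)O3)[C@H](c2ccc(OCc4ccccc4)cc2)c2c(OCc4ccccc4)cc(OCc4ccccc4)cc12
F3 | step 16 | 1-[4-(benzyloxy)benzyl]indan-1-ol from F2 (both C1 epimers) | OC1(Cc2ccc(OCc4ccccc4)cc2)[C@@H](c2cc3c(c(OC(=O)N(CC)CC)c2)[C@H](c2cc(OCc4ccccc4)cc(OCc4ccccc4)c2)[C@@H](c2ccc(OCc4ccccc4)cc2)O3)[C@H](c2ccc(OCc4ccccc4)cc2)c2c(OCc4ccccc4)cc(OCc4ccccc4)cc12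
F4 | step 10 | [4-(allyloxy)-2,6-dihydroxyphenyl][3,5-bis(benzyloxy)phenyl]methanol (racemic) | OC(c1cc(OCc2ccccc2)cc(OCc2ccccc2)c1)c1c(O)cc(OCC=C)cc1O
F5 | step 10 | [4-(benzyloxy)benzyl]dimethylsulfonium chloride | [Cl-].C[S+](C)Cc1ccc(OCc2ccccc2)cc1
F6 | step 10 | (±)-trans-6-(allyloxy)-2-[4-(benzyloxy)phenyl]-3-[3,5-bis(benzyloxy)phenyl]-2,3-dihydrobenzofuran-4-ol (racemate of 20) | C=CCOc1cc2c(c(O)c1)C(c1cc(OCc3ccccc3)cc(OCc3ccccc3)c1)C(c1ccc(OCc3ccccc3)cc1)O2
F7 | step 4 | (1R)-5,7-bis(benzyloxy)-1-[4-(benzyloxy)phenyl]-1H-inden-3-yl trifluoromethanesulfonate | FC(F)(F)S(=O)(=O)OC1=C[C@H](c2ccc(OCc3ccccc3)cc2)c2c(OCc3ccccc3)cc(OCc3ccccc3)cc12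
F8 | step 4 | [4-(benzyloxy)benzyl]zinc chloride | Cl[Zn]Cc1ccc(OCc2ccccc2)cc1
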